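**Retrosynthetic overview**
- Pongaflavanol ⇒ tunicatachalcone (the open, dearomatised chalcone). The O1–C2 bond and the C4–H bond are made in one operation: a reversible 6-endo oxa-Michael ring closure (chalcone → flavanone, as in the plant) coupled to enantioselective transfer hydrogenation of the matched flavanone. This sets C2 and C4.
- Tunicatachalcone ⇒ gem-diprenyl acetyl dienone + benzaldehyde (Claisen–Schmidt).
- gem-Diprenyl acetyl dienone ⇒ 2',4'-dihydroxy-6'-methoxyacetophenone + 2 prenyl bromide (dearomative C3 gem-prenylation, mimicking the prenyltransferase step).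
- Ring order: the A ring is bought as the arene and dearomatised first, the B ring comes from benzaldehyde, and the pyran C ring is closed last.

Assumption: 2',4'-dihydroxy-6'-methoxyacetophenone is treated as an inexpensive catalogue chemical.

**Step 1**
Reactants: 1 2',4'-dihydroxy-6'-methoxyacetophenone; 2 prenyl bromide (2.3 equiv)
Product: 4 4-acetyl-5-hydroxy-3-methoxy-6,6-bis(3-methylbut-2-en-1-yl)cyclohexa-2,4-dien-1-one, via mono-prenyl ketone 3 (not isolated)
Conditions: 10% aq KOH (3.5 equiv), 0 °C → rt; acidify to pH 4; chromatography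
Reagents that add atoms: prenyl bromide, CC(C)=CCBr
Why: Alkylative dearomatisation of an acylphloroglucinol-type phenoxide: in water the dianion is C-alkylated at C3 (the carbon flanked by both O−), and mono-prenyl ketone 3 is alkylated again at the same, now most electron-rich, carbon to give the vinylogous-acid dienone (the lupulone-type gem-diprenylation known for acylphloroglucinols); C5- and O-prenylated isomers are removed by chromatography (expect 30–40%) and no stereocentre is formed.

**Step 2**
Reactants: 4 gem-diprenyl acetyl dienone; 5 benzaldehyde (1.5 equiv)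
Product: 7 tunicatachalcone (5-hydroxy-3-methoxy-6,6-bis(3-methylbut-2-en-1-yl)-4-[(2E)-3-phenylprop-2-enoyl]cyclohexa-2,4-dien-1-one), via aldol adduct 6 (not isolated)
Conditions: 50% aq KOH, EtOH, 0 °C → rt, 24–48 h; then cold 1 M HCl to pH 4
Reagents that add atoms: benzaldehyde, O=Cc1ccccc1
Why: Claisen–Schmidt condensation: the dianion of 4 (enol O–H, then acetyl CH3) adds to benzaldehyde and aldol 6 loses water by E1cB to the thermodynamic E-enone; as an anion the ring vinylogous ester resists hydroxide, the prenyl groups are inert to base, and the same condensation is known for other gem-dialkylated acetylphloroglucinol dienones.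

**Step 3**
Reactants: 7 tunicatachalcone
Product: 10 pongaflavanol ((2S,4S)-4-hydroxy-5-methoxy-8,8-bis(3-methylbut-2-en-1-yl)-2-phenyl-3,4-dihydro-2H-chromen-7(8H)-one), via (2R)-flavanone 8 (not isolated), via (2S)-flavanone 9 (not isolated)
Conditions: HCO2H (3 equiv)/Et3N (4 equiv), EtOAc, 40 °C, 2 h; then RuCl[(S,S)-TsDPEN](p-cymene) (3 mol%), 40 °C, 24–48 h; NaHCO3 work-up, Et3N-deactivated silica
Reagents that add atoms: none
Why: Proposed new method: the acidic enol O–H of 7 (vinylogous acid, estimated pKa about 5–6) adds reversibly to its own enone in the Et3NH+/formate buffer (6-endo oxa-Michael, the non-enzymatic counterpart of chalcone isomerase), and because the ring oxygen is an excellent leaving group the flavanones 8 and 9 reopen by E1cB, so 7, 8 and 9 interconvert; the (S,S)-Ru–H delivers hydride to the Re face of C4=O (same sense as for acetophenone and 4-chromanone, giving 4S) and does so fast only on matched 9, where that face is anti to the 2-phenyl group, giving the 2,4-cis alcohol, while mismatched 8 is funnelled back through 7 into 9 (dynamic kinetic resolution sets C2 as S); C7=O is spared as a doubly vinylogous ester flanked by the quaternary C8, the open form rests largely as its poorly electrophilic enolate, and the closest known reactions are Noyori–Ikariya asymmetric transfer hydrogenation of racemic flavanones with kinetic resolution to cis-flavan-4-ols and the base-mediated chalcone ⇌ flavanone isomerisation.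

**Compound list**
1 | 1-(2,4-dihydroxy-6-methoxyphenyl)ethan-1-one (2',4'-dihydroxy-6'-methoxyacetophenone) | COc1cc(O)cc(O)c1C(C)=O | starting material
2 | prenyl bromide (1-bromo-3-methylbut-2-ene) | CC(C)=CCBr | starting material
3 | 1-[2,4-dihydroxy-6-methoxy-3-(3-methylbut-2-en-1-yl)phenyl]ethan-1-one (mono-prenyl ketone, formed in the flask) | COc1cc(O)c(CC=C(C)C)c(O)c1C(C)=O | intermediate
4 | 4-acetyl-5-hydroxy-3-methoxy-6,6-bis(3-methylbut-2-en-1-yl)cyclohexa-2,4-dien-1-one | COC1=CC(=O)C(CC=C(C)C)(CC=C(C)C)C(O)=C1C(C)=O | intermediate
5 | benzaldehyde | O=Cc1ccccc1 | starting material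
6 | 5-hydroxy-4-(3-hydroxy-3-phenylpropanoyl)-3-methoxy-6,6-bis(3-methylbut-2-en-1-yl)cyclohexa-2,4-dien-1-one (racemic aldol adduct, formed in the flask) | COC1=CC(=O)C(CC=C(C)C)(CC=C(C)C)C(O)=C1C(=O)CC(O)c1ccccc1 | intermediate
7 | tunicatachalcone, 5-hydroxy-3-methoxy-6,6-bis(3-methylbut-2-en-1-yl)-4-[(2E)-3-phenylprop-2-enoyl]cyclohexa-2,4-dien-1-one | COC1=CC(=O)C(CC=C(C)C)(CC=C(C)C)C(O)=C1C(=O)/C=C/c1ccccc1 | intermediate
8 | (2R)-5-methoxy-8,8-bis(3-methylbut-2-en-1-yl)-2-phenyl-2,3-dihydro-4H-chromene-4,7(8H)-dione (formed in the flask, returns to 7) | COC1=CC(=O)C(CC=C(C)C)(CC=C(C)C)C2=C1C(=O)C[C@H](c1ccccc1)O2 | intermediate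
9 | (2S)-5-methoxy-8,8-bis(3-methylbut-2-en-1-yl)-2-phenyl-2,3-dihydro-4H-chromene-4,7(8H)-dione (formed in the flask, reduced) | COC1=CC(=O)C(CC=C(C)C)(CC=C(C)C)C2=C1C(=O)C[C@@H](c1ccccc1)O2 | intermediate
10 | pongaflavanol, (2S,4S)-4-hydroxy-5-methoxy-8,8-bis(3-methylbut-2-en-1-yl)-2-phenyl-3,4-dihydro-2H-chromen-7(8H)-one (2-Ph and 4-OH cis) | COC1=CC(=O)C(CC=C(C)C)(CC=C(C)C)C2=C1[C@@H](O)C[C@@H](c1ccccc1)O2 | target

**Totals**
Total step count: 3. Longest linear sequence: 3 steps (1 → 4 → 7 → 10).

**Steps most likely to fail, in order of risk**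

Step 3. The Ru–H may reduce the C=C of the open chalcone (giving the dihydrochalcone) faster than the flavanone C4=O. Ring closure of the stabilised enolate may be slow, and the acidic enol may bind the catalyst. Fallback, setting out from 7 and coming back to the route at 10: ring closure and reduction are decoupled and the stereochemistry is obtained by resolution. Compound 7 is equilibrated with NaOAc/AcOH in EtOH at 60 °C, the racemic flavanone (8 + 9) is isolated by chromatography, and unchanged 7 is recycled. Luche reduction (NaBH4, CeCl3·7H2O, MeOH, −78 °C) attacks the less hindered, less deactivated C4=O anti to the 2-phenyl group and gives the racemic 2,4-cis-flavan-4-ol, that is 10 together with its mirror image (2R,4R)-4-hydroxy-5-methoxy-8,8-bis(3-methylbut-2-en-1-yl)-2-phenyl-3,4-dihydro-2H-chromen-7(8H)-one F2. Preparative chiral SFC separates the two and delivers 10.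

Step 1. C5- versus C3-alkylation, O-alkylation and over- or under-alkylation can all lower the yield of 4. Fallback, setting out from 1 and coming back at 4: the two C–C bonds are made in separate operations by different mechanisms. Compound 1 is mono-prenylated with 1.0 equiv of 2 (aq KOH, 0 °C), and mono-prenyl ketone 3 is isolated and freed from its 5-isomer and from O-ethers by chromatography. Compound 3 is then dearomatised under neutral conditions by a Pd(0)-catalysed Tsuji–Trost prenylation (Pd(PPh3)4, tert-butyl prenyl carbonate, THF, rt). The soft π-prenyl electrophile alkylates carbon only, and exact stoichiometry stops over-alkylation, giving 4. No compound outside the list is made (F0).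

Step 2. The dianion of 4 may enolise sluggishly, and hydroxide may attack the vinylogous ester or deacetylate the ketone. Fallback, setting out from 1 and coming back at 7: the order of events is reversed so that the aldol runs on the aromatic ketone. Compounds 1 and 5 give, with KOH in EtOH at rt, the chalcone cardamonin, (E)-1-(2,4-dihydroxy-6-methoxyphenyl)-3-phenylprop-2-en-1-one F1. F1 is then gem-diprenylated at C3' with 2 (aq KOH, 0 °C → rt), the plant's own order, to give 7 directly.

**Further compounds**
F0 | step 1 | none | none
F1 | step 2 | cardamonin, (E)-1-(2,4-dihydroxy-6-methoxyphenyl)-3-phenylprop-2-en-1-one | COc1cc(O)cc(O)c1C(=O)/C=C/c1ccccc1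
F2 | step 3 | (2R,4R)-4-hydroxy-5-methoxy-8,8-bis(3-methylbut-2-en-1-yl)-2-phenyl-3,4-dihydro-2H-chromen-7(8H)-one (enantiomer of 10) | COC1=CC(=O)C(CC=C(C)C)(CC=C(C)C)C2=C1[C@H](O)C[C@H](c1ccccc1)O2
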